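A conversion curve that goes flat with starting material unused can pass for an equilibrium, and that reading can send you to the wrong remedy. Here is the flask, followed so far as run zeta, and what is asked of it.

- zeta: starting material 0.50 M; partner 3 equiv; second substrate 2 equiv; precatalyst 2 mol%; impurity 11 mM; the very flask that is asked about, followed so far
- flask: starting material 0.50 M; partner 3.00 equiv; second substrate 2.00 equiv; precatalyst 2 mol%; impurity 11 mM; time 15 min

zeta run (percent of the starting material charged)

| time / min | target / % |
|---|---|
| 2.00 | 14.8 |
| 4.00 | 25.3 |
| 5.00 | 28.6 |
| 8.00 | 33.9 |
| 10.0 | 35.4 |

(readings scatter by 0.3 percentage points)

- west: change nothing and wait 5.0 min more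
- north: at 15 min take out 90% of the target then present, then wait 5.0 min
- east: at 15 min add precatalyst, 100% of the amount charged, then wait 5.0 min

- removed target is counted in
- additions bring no volume worth counting

1. target, in percent of the starting material first charged, at 15 min
2. what to do for the largest gain in target; "none" if nothing gains more than 2 percentage points (west / north / east / none)
3. target present, with what was taken out counted in, in percent of the starting material first charged, after west
4. target present, with what was taken out counted in, in percent of the starting material first charged, after north

My own bracket comes first. The floor is the last reading, 35.4% at 10.0 min. For a loose ceiling, hold the last gain of 1.5 percentage points per 2.00 min up to 15 min, which gives 39.1%. The last slopes fall at about 0.343 min⁻¹, and if that decay holds, the tail sums to a tighter ceiling of 36.9%.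

The curve's shape can't say why it stops, so compare the charges. Take 11 mM of impurity over 10.0 mM of catalyst charged as precatalyst: that is 1.10, and I call it the poison ratio, impurity per catalyst charged. Above one, the flask can hold enough impurity to titrate its catalyst, a case of catalyst poisoning. So I expect the plateau to be a dead catalyst, north to add what west adds, and east to work, since its dose of 10.0 mM meets about 1.00 mM of spare impurity.

The forecast gives 36.7%, inside my bracket, and 36.9% after west. But it says “so this is an equilibrium”, chooses north, and puts north at 48%, far above my ceiling.

The flask gives 36.8%, then 36.9% after west and 36.9% after north, each a gain of 0.12 points, while east gains 58 points; the best choice is east. At 15.0 min, 94.2% of the catalyst stands as spent catalyst B and 0.0526% as free catalyst. The poison ratio of the east dose, 1.58 mM of impurity left over 10.0 mM of new catalyst, is 0.158, well below one.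

    starting material + partner + free catalyst → free catalyst + target (k = 2.20 M⁻² s⁻¹)
    second substrate + partner + free catalyst → free catalyst + second product (k = 0.0320 M⁻² s⁻¹)
    partner + free catalyst → spent catalyst A (k = 0.00270 M⁻¹ s⁻¹)
    free catalyst + impurity → spent catalyst B (k = 13.0 M⁻¹ s⁻¹)
    precatalyst → free catalyst (k = 0.00750 s⁻¹)

In the neighbour flask with 0.85 M of starting material, the loading held, 17.0 mM of catalyst meets the same impurity, so the poison ratio is 0.647. That predicts about 64.7% of the catalyst lost to impurity, since the impurity stands below the catalyst charged. Computed, this neighbour flask reaches 98.9% target at 15.0 min, with 64.7% of its catalyst as spent catalyst B, 32.8% as spent catalyst A, 2.36% as free catalyst and 0.117% as precatalyst.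

All runs were computed for substances that don't exist, and the scatter is random.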